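Read at 25 min, the flask is either at rest or merely slow, and two chemists disagree over which.

in all of them: left-handed substrate 0.20 M; right-handed substrate 0.20 M
- red: reagent 1 equiv (fed, over 20 s); precatalyst 0.05 mol%; run made earlier; the fed solution adds 0.20 times the starting volume
- ochre: reagent 1 equiv (fed, over 20 s); precatalyst 0.2 mol%; run made earlier; the fed solution adds 0.20 times the starting volume
- flask: reagent 1.00 equiv (fed, over 20 s); precatalyst 0.1 mol%; the fed solution adds 0.20 times the starting volume; time 25 min

| run | time / min | left-handed substrate / % | left-handed product / % | right-handed substrate / % |
|---|---|---|---|---|
| red | 1.33 | 29.9 | 19.8 | 39.6 |
| red | 4.00 | 20.2 | 31.2 | 32.3 |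
| red | 8.00 | 18.1 | 31.9 | 31.4 |
| red | 10.0 | 19.1 | 31.8 | 31.4 |
| red | 15.0 | 18.4 | 31.9 | 31.5 |
| ochre | 3.00 | 18.3 | 31.8 | 31.5 |
| ochre | 6.00 | 18.2 | 31.8 | 31.5 |
| ochre | 10.0 | 18.7 | 32.0 | 31.6 |
| ochre | 12.0 | 17.9 | 31.8 | 31.5 |
| ochre | 15.0 | 18.3 | 31.8 | 31.9 |

(scatter of a reading: 0.3 percentage points)

- catalyst is single-handed; left-handed substrate and right-handed substrate are mirror images of each other, charged as a racemate, each of them at the stated concentration
- charges are per starting volume, the dose included; the dosed solution carries all of it
- the reaction counts as stopped when no species that holds the left-handed substrate and right-handed substrate together changes by six tenths of a point or more over the second half of the time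

- which holds at 25 min: what has brought the reaction to rest, or that it has not come to rest (no working catalyst is left / the reagent has run out first / all of the left-handed substrate has reacted / it is still moving)
- part of the left-handed substrate and right-handed substrate together gone at 25 min
- the left-handed product standing at 25 min, as a percentage of the left-handed substrate and right-handed substrate together charged
- the right-handed substrate standing at 25 min, as a percentage of the left-handed substrate and right-handed substrate together charged

The first holds a clock view: catalyst sets how far the reaction has got, so a loading between the red and ochre ones should land between them. The second holds a budget view. If each substrate molecule removed burns one reagent, the reagent is the limiting reagent, and the reagent budget B, the share of the pool of both substrates that the charge can remove, is the equivalents divided by two: 50.0 %.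

The clock view fits the red run at 1.33 min, where 30.5 % has gone, less than B. That is its region: readings taken before the conversion reaches B. Later the last readings show 50.1 % gone at 0.05 mol% and 49.8 % at 0.2 mol%, which is agreement within the scatter, and both stand close to B.

My own reckoning takes the budget side. The red run's left-handed product and right-handed substrate hold within the scatter from 8.00 min, and the flask has more precatalyst than that run and runs longer, to 25 min. Left-handed substrate lost reappears as left-handed product, so, as fractions of the pool and with B gone, right-handed substrate S and left-handed product P obey S − P = 0.5 − B, here 0 percentage points. I therefore expect both at the mean of their last readings in the red and ochre runs, 31.8 %.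

The forecast also takes that side: the reagent has run out first, with 50.1 % gone, 31.8 % left-handed product and 31.6 % right-handed substrate, the last differing slightly from mine. Its ground: “Total consumed is about 50% of the substrate pool, which is exactly 1 equiv of reagent relative to the left-handed substrate”.

The outcome in the flask is that the reagent has run out first, with reagent at 0 % of its charge, 50.0 % gone, 31.7 % left-handed product and 31.7 % right-handed substrate.

    reagent + catalyst + left-handed substrate → catalyst + left-handed product (k = 1500 M⁻² s⁻¹)
    reagent + catalyst + right-handed substrate → catalyst + right-handed product (k = 680 M⁻² s⁻¹)
    precatalyst → catalyst (k = 0.0200 s⁻¹)

The conversion in the flask is close to B, and 37 % of the charged left-handed substrate remains there. B also gives the margin on the reagent charge: the conversion has moved by 5 points at 0.900 equiv, where B is 45.0 %.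

In a neighbouring flask with 0.600 equiv of reagent, other charges and the time as here, B is 30.0 % and S − P is 20 points. That flask computes to 30.0 % gone, with 19.8 % left-handed product and 39.8 % right-handed substrate.

The earlier runs and the new flask are calculated from invented constants, and the scatter is random.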